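The oxolane ring (O1, C2 carrying the 4-hydroxyphenyl group, C3, C4, C5H2) is cut at O1–C2 and C3–C4. Its O1–C5–C4 unit is an alkoxide–allyl 1,3-dipole and C2–C3 an arylidene malonate. One palladium-catalysed [3+2] cycloaddition of a racemic 2-(1-arylethenyl)oxirane with a silyl-protected benzylidene malonate therefore builds the ring, both ring bonds and the C2 and C4 stereocentres, with the ligand choosing the enantiomer. The 1-arylethenyl group on C4 is a latent anisoyl group, and the geminal diester is trimmed to the C3 hydroxymethyl arm. Thermodynamic equilibration sets C3 and a reagent-controlled ketone reduction sets the carbinol centre.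

Key step: step 5

Assumption: the (R,R) antipode of the DACH-phenyl diphosphine is taken to give the (4R) cycloadduct, by analogy with dynamic kinetic asymmetric additions to butadiene monoepoxide; should the sense be opposite, the (S,S) ligand is used and nothing else changes.

Remark: ring atoms are numbered O1, C2 (aryl), C3, C4, C5 throughout. The descriptors at C2, C3 and C4 change between 9, 10/11 and 13–17 only because substituent priorities change; no centre is inverted after step 7.

Step 1
Reactants: 1 4-methoxyphenylacetaldehyde
Product: 3 2-(4-methoxyphenyl)prop-2-enal, via Mannich base 2 (not isolated)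
Conditions: Me2N+=CH2 I− (1.5 equiv), Et3N (3 equiv), CH2Cl2, rt
Reagents that add atoms: dimethyl(methylidene)ammonium iodide (Eschenmoser's salt), C=[N+](C)C.[I-]
Why: Mannich reaction of the enolisable arylacetaldehyde with the preformed iminium salt and E1cB loss of dimethylamine from the β-amino aldehyde (Eschenmoser methylenation) should give the 2-arylacrolein, which is used at once because such enals dimerise on standing.

Step 2
Reactants: 3 2-(4-methoxyphenyl)prop-2-enal
Product: 4 racemic 2-[1-(4-methoxyphenyl)ethenyl]oxirane
Conditions: Me3S+ I− (1.3 equiv), n-BuLi (1.25 equiv), THF, −10 °C; then 3, −10 °C → rt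
Reagents that add atoms: trimethylsulfonium iodide, C[S+](C)C.[I-]
Why: Corey–Chaykovsky epoxidation, in which the unstabilised sulfonium methylide adds 1,2 to the enal and the betaine closes to the oxirane without touching the alkene; the new centre forms as a racemate, which the key step is designed to accept.

Step 3
Reactants: 5 4-hydroxybenzaldehyde
Product: 6 4-(triisopropylsilyloxy)benzaldehyde
Conditions: TIPSCl (1.1 equiv), imidazole (2 equiv), DMF, rt
Reagents that add atoms: chlorotri(propan-2-yl)silane (TIPSCl), CC(C)[Si](Cl)(C(C)C)C(C)C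
Why: Imidazole-promoted O-silylation of the phenol; the hindered triisopropylsilyl aryl ether is the silyl ether most resistant to the basic and nucleophilic steps ahead and is later removed by fluoride without touching acetates.

Step 4
Reactants: 6 4-(triisopropylsilyloxy)benzaldehyde; 7 dimethyl malonate
Product: 8 dimethyl 2-[4-(triisopropylsilyloxy)benzylidene]malonate
Conditions: piperidine (10 mol %), AcOH (10 mol %), toluene, reflux, Dean–Stark trap
Reagents that add atoms: none
Why: Knoevenagel condensation through the piperidinium iminium ion with azeotropic removal of water; the symmetrical malonate makes alkene geometry irrelevant.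

Step 5
Reactants: 4 racemic 2-[1-(4-methoxyphenyl)ethenyl]oxirane (1.5 equiv); 8 dimethyl 2-[4-(triisopropylsilyloxy)benzylidene]malonate
Product: 9 dimethyl (2S,4R)-4-[1-(4-methoxyphenyl)ethenyl]-2-[4-(triisopropylsilyloxy)phenyl]oxolane-3,3-dicarboxylate (2,4-cis)
Conditions: Pd2(dba)3·CHCl3 (2.5 mol %), (1R,2R)-N,N'-bis[2-(diphenylphosphino)benzoyl]cyclohexane-1,2-diamine (7.5 mol %), THF, rt
Reagents that add atoms: none
Why: Zerovalent palladium opens the strained allylic C–O bond of 4 to a 2-aryl-π-allylpalladium alkoxide, whose oxygen adds reversibly to the β-carbon of 8 (oxa-Michael, O1–C2) before the malonate carbanion alkylates the internal allyl terminus (C3–C4); this is the known palladium-catalysed [3+2] cycloaddition of vinyl epoxides with doubly activated alkenes. The oxolane closes in a 5-exo-trig sense (carbanion onto the allyl terminus held two atoms from O1, alkene left exocyclic), the seven-membered alternative at the CH2 terminus being far slower. C4 is controlled by the chiral diphosphine: the two diastereomeric allyl complexes exchange faces through the η1 form at the unsubstituted CH2 terminus faster than they cyclise, so both enantiomers of 4 converge on one product (dynamic kinetic asymmetric transformation). C2 is controlled relative to C4 in the ring-closing transition state, because the oxa-Michael adducts equilibrate and the envelope with the C2 aryl group and the C4 allylpalladium unit both pseudo-equatorial leads to the 2,4-cis ring. The step thus needs branched regioselectivity, 2,4-cis diastereoselectivity and one absolute sense, secured by the short O1–C5–C4 tether, by the reversibility that the two ester groups give the oxa-Michael step, and by the ligand; any 2,4-trans isomer is separated here by chromatography, since it would otherwise be carried on as a stereoisomeric impurity.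

Step 6
Reactants: 9 dimethyl (2S,4R)-4-[1-(4-methoxyphenyl)ethenyl]-2-[4-(triisopropylsilyloxy)phenyl]oxolane-3,3-dicarboxylate
Product: 10 methyl (2R,4S)-4-[1-(4-methoxyphenyl)ethenyl]-2-[4-(triisopropylsilyloxy)phenyl]oxolane-3-carboxylate (mixture of C3 epimers)
Conditions: LiCl (3 equiv), H2O (2 equiv), DMSO, 140 °C
Reagents that add atoms: none
Why: Krapcho dealkoxycarbonylation (SN2 demethylation by chloride, loss of CO2, protonation of the ester enolate by water) should remove one ester; C3 forms without control and is corrected in step 7, and ring opening by β-elimination of O1 is stereoelectronically disfavoured as the reverse of a 5-endo-trig closure.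

Step 7
Reactants: 10 methyl (2R,4S)-4-[1-(4-methoxyphenyl)ethenyl]-2-[4-(triisopropylsilyloxy)phenyl]oxolane-3-carboxylate (C3 epimers)
Product: 11 methyl (2R,3R,4S)-4-[1-(4-methoxyphenyl)ethenyl]-2-[4-(triisopropylsilyloxy)phenyl]oxolane-3-carboxylate (2,3-trans, 3,4-trans)
Conditions: NaOMe (0.2 equiv), MeOH/THF, 0 °C → rt
Reagents that add atoms: none
Why: Base-mediated epimerisation through the ester enolate under thermodynamic control should place the C3 ester trans to both the C2 aryl and C4 alkenyl groups, which are fixed and mutually cis; catalytic methoxide cannot transesterify a methyl ester and the hindered aryl silyl ether should survive the short, dilute exposure.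

Step 8
Reactants: 11 methyl (2R,3R,4S)-4-[1-(4-methoxyphenyl)ethenyl]-2-[4-(triisopropylsilyloxy)phenyl]oxolane-3-carboxylate
Product: 13 methyl (2R,3R,4R)-4-(4-methoxybenzoyl)-2-[4-(triisopropylsilyloxy)phenyl]oxolane-3-carboxylate, via secondary ozonide 12 (not isolated)
Conditions: O3, CH2Cl2, −78 °C (Sudan Red 7B end point); Me2S, −78 °C → rt
Reagents that add atoms: ozone, [O-][O+]=O
Why: Ozonolysis (Criegee mechanism) of the electron-rich 1,1-disubstituted alkene, which should react far faster than the arenes when the end point is marked by the dye, followed by neutral reductive work-up, unmasks the aryl ketone without disturbing the now epimerisable C4 centre, which already holds its preferred trans arrangement.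

Step 9
Reactants: 13 methyl (2R,3R,4R)-4-(4-methoxybenzoyl)-2-[4-(triisopropylsilyloxy)phenyl]oxolane-3-carboxylate
Product: 14 methyl (2R,3R,4R)-4-[(S)-hydroxy(4-methoxyphenyl)methyl]-2-[4-(triisopropylsilyloxy)phenyl]oxolane-3-carboxylate
Conditions: (R)-1-methyl-3,3-diphenyltetrahydro-1H,3H-pyrrolo[1,2-c][1,3,2]oxazaborole [(R)-Me-CBS, 20 mol %], BH3·SMe2 (1.0 equiv), THF, −20 °C; MeOH quench
Reagents that add atoms: none
Why: Corey–Bakshi–Shibata reduction, in which the ketone binds the catalyst boron anti to the aryl (large) group and the coordinated borane delivers hydride to one face, so the (R)-catalyst should give the (S)-carbinol; the Felkin–Anh preference of C4 (C3 as large substituent) is expected to point the same way, and the ester is not reduced at this temperature.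

Step 10
Reactants: 14 methyl (2R,3R,4R)-4-[(S)-hydroxy(4-methoxyphenyl)methyl]-2-[4-(triisopropylsilyloxy)phenyl]oxolane-3-carboxylate
Product: 15 [(2R,3S,4R)-4-[(S)-hydroxy(4-methoxyphenyl)methyl]-2-[4-(triisopropylsilyloxy)phenyl]oxolan-3-yl]methanol
Conditions: LiBH4 (2 equiv), THF, 0 °C → rt
Reagents that add atoms: none
Why: Hydride reduction of the methyl ester to the primary alcohol with LiBH4, which spares the aryl silyl ether and the benzylic ring ether; no stereocentre is touched, and lactonisation of 14 is not a competitor because it would need a trans-fused bicyclic lactone.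

Step 11
Reactants: 15 [(2R,3S,4R)-4-[(S)-hydroxy(4-methoxyphenyl)methyl]-2-[4-(triisopropylsilyloxy)phenyl]oxolan-3-yl]methanol
Product: 16 [(2R,3S,4R)-4-[(S)-acetoxy(4-methoxyphenyl)methyl]-2-[4-(triisopropylsilyloxy)phenyl]oxolan-3-yl]methyl acetate
Conditions: Ac2O (3 equiv), pyridine, 4-(dimethylamino)pyridine (5 mol %), CH2Cl2, 0 °C → rt
Reagents that add atoms: acetic anhydride, CC(=O)OC(C)=O
Why: Nucleophile-catalysed acylation of the primary and the secondary benzylic hydroxyl groups under basic conditions, which avoid ionisation at the 4-methoxybenzylic carbon, so its configuration is retained.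

Step 12
Reactants: 16 [(2R,3S,4R)-4-[(S)-acetoxy(4-methoxyphenyl)methyl]-2-[4-(triisopropylsilyloxy)phenyl]oxolan-3-yl]methyl acetate
Product: 17 [(2R,3S,4R)-4-[(S)-acetoxy(4-methoxyphenyl)methyl]-2-(4-hydroxyphenyl)oxolan-3-yl]methyl acetate (CNP0231272.1)
Conditions: Bu4NF (1.1 equiv), AcOH (1.1 equiv), THF, 0 °C
Reagents that add atoms: none
Why: Fluoride-induced cleavage of the aryl silyl ether through a pentacoordinate fluorosilicate; the acetic acid buffer protonates the phenoxide at once, which should prevent acetate cleavage or migration and quinone methide opening of the ring at C2.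

Compound list
1 | 4-methoxyphenylacetaldehyde | COc1ccc(CC=O)cc1 | starting material
2 | 3-(dimethylamino)-2-(4-methoxyphenyl)propanal (Mannich base, racemic) | COc1ccc(C(CN(C)C)C=O)cc1 | intermediate
3 | 2-(4-methoxyphenyl)prop-2-enal | COc1ccc(C(=C)C=O)cc1 | intermediate
4 | racemic 2-[1-(4-methoxyphenyl)ethenyl]oxirane | COc1ccc(C(=C)C2CO2)cc1 | intermediate
5 | 4-hydroxybenzaldehyde | O=Cc1ccc(O)cc1 | starting material
6 | 4-(triisopropylsilyloxy)benzaldehyde | CC(C)[Si](Oc1ccc(C=O)cc1)(C(C)C)C(C)C | intermediate
7 | dimethyl malonate | COC(=O)CC(=O)OC | starting material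
8 | dimethyl 2-[4-(triisopropylsilyloxy)benzylidene]malonate | COC(=O)C(=Cc1ccc(O[Si](C(C)C)(C(C)C)C(C)C)cc1)C(=O)OC | intermediate
9 | dimethyl (2S,4R)-4-[1-(4-methoxyphenyl)ethenyl]-2-[4-(triisopropylsilyloxy)phenyl]oxolane-3,3-dicarboxylate | COc1ccc(C(=C)[C@H]2CO[C@@H](c3ccc(O[Si](C(C)C)(C(C)C)C(C)C)cc3)C2(C(=O)OC)C(=O)OC)cc1 | intermediate
10 | methyl (2R,4S)-4-[1-(4-methoxyphenyl)ethenyl]-2-[4-(triisopropylsilyloxy)phenyl]oxolane-3-carboxylate, C3 epimers | COc1ccc(C(=C)[C@H]2CO[C@@H](c3ccc(O[Si](C(C)C)(C(C)C)C(C)C)cc3)C2C(=O)OC)cc1 | intermediate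
11 | methyl (2R,3R,4S)-4-[1-(4-methoxyphenyl)ethenyl]-2-[4-(triisopropylsilyloxy)phenyl]oxolane-3-carboxylate | COc1ccc(C(=C)[C@H]2CO[C@@H](c3ccc(O[Si](C(C)C)(C(C)C)C(C)C)cc3)[C@@H]2C(=O)OC)cc1 | intermediate
12 | methyl (2R,3R,4R)-4-[3-(4-methoxyphenyl)-1,2,4-trioxolan-3-yl]-2-[4-(triisopropylsilyloxy)phenyl]oxolane-3-carboxylate (secondary ozonide, both configurations at the trioxolane carbon) | COc1ccc(C4(OCOO4)[C@H]2CO[C@@H](c3ccc(O[Si](C(C)C)(C(C)C)C(C)C)cc3)[C@@H]2C(=O)OC)cc1 | intermediate
13 | methyl (2R,3R,4R)-4-(4-methoxybenzoyl)-2-[4-(triisopropylsilyloxy)phenyl]oxolane-3-carboxylate | COc1ccc(C(=O)[C@H]2CO[C@@H](c3ccc(O[Si](C(C)C)(C(C)C)C(C)C)cc3)[C@@H]2C(=O)OC)cc1 | intermediate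
14 | methyl (2R,3R,4R)-4-[(S)-hydroxy(4-methoxyphenyl)methyl]-2-[4-(triisopropylsilyloxy)phenyl]oxolane-3-carboxylate | COc1ccc([C@@H](O)[C@H]2CO[C@@H](c3ccc(O[Si](C(C)C)(C(C)C)C(C)C)cc3)[C@@H]2C(=O)OC)cc1 | intermediate
15 | [(2R,3S,4R)-4-[(S)-hydroxy(4-methoxyphenyl)methyl]-2-[4-(triisopropylsilyloxy)phenyl]oxolan-3-yl]methanol | COc1ccc([C@@H](O)[C@H]2CO[C@@H](c3ccc(O[Si](C(C)C)(C(C)C)C(C)C)cc3)[C@@H]2CO)cc1 | intermediate
16 | [(2R,3S,4R)-4-[(S)-acetoxy(4-methoxyphenyl)methyl]-2-[4-(triisopropylsilyloxy)phenyl]oxolan-3-yl]methyl acetate | COc1ccc([C@@H](OC(C)=O)[C@H]2CO[C@@H](c3ccc(O[Si](C(C)C)(C(C)C)C(C)C)cc3)[C@@H]2COC(C)=O)cc1 | intermediate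
17 | [(2R,3S,4R)-4-[(S)-acetoxy(4-methoxyphenyl)methyl]-2-(4-hydroxyphenyl)oxolan-3-yl]methyl acetate | COc1ccc([C@@H](OC(C)=O)[C@H]2CO[C@@H](c3ccc(O)cc3)[C@@H]2COC(C)=O)cc1 | target

Total step count: 12.
Longest linear sequence: 10 steps (steps 1, 2 and 5–12; the branch through steps 3, 4 and 5–12 is equally long).

Steps most likely to fail

Step 5. The epoxide may be consumed by isomerisation or oligomerisation of the zwitterion before the electron-rich acceptor traps it, and ring closure may discriminate too little between the cis and trans envelopes or between the two allyl faces. The fallback sets out from 4 and comes back to the route at 9. Epoxide 4 is treated with CO2 (1 atm) and the zerovalent palladium complex Pd(PPh3)4 (2 mol %) in THF at rt to give the racemic cyclic carbonate 4-[1-(4-methoxyphenyl)ethenyl]-1,3-dioxolan-2-one F1, a storable dipole precursor. F1 and 8 are then combined with Pd2(dba)3·CHCl3 and a chiral BINOL-derived phosphoramidite ligand in toluene. Loss of CO2 makes ionisation irreversible and gives the same alkoxide–allyl zwitterion, in a ligand manifold established for cis- and enantioselective [3+2] cycloadditions with doubly activated alkenes; the product is 9.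

Step 9. Facial selectivity may be poor because the α-branched ring carbon competes with the aryl group for the role of large substituent in the catalyst–ketone complex. The fallback sets out from 13 and comes back at 14. Ketone 13 is reduced under substrate control (NaBH4, CeCl3·7H2O, MeOH/THF, −40 °C), and 14 is separated by chromatography from its carbinol epimer, methyl (2R,3R,4R)-4-[(R)-hydroxy(4-methoxyphenyl)methyl]-2-[4-(triisopropylsilyloxy)phenyl]oxolane-3-carboxylate F2. F2 is returned to 13 with Dess–Martin periodinane (NaHCO3, CH2Cl2, 0 °C) and reduced again, so the material converges on 14.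

Step 6. At 140 °C chloride and the hydroxide generated may cleave the aryl silyl ether, and the liberated phenoxide can open the ring through a quinone methide and erode C2. The fallback sets out from 9 and comes back at 10. One ester of 9 is hydrolysed under neutral conditions with Me3SnOH (1,2-dichloroethane, 80 °C) to the malonic half-ester (2S,4R)-3-(methoxycarbonyl)-4-[1-(4-methoxyphenyl)ethenyl]-2-[4-(triisopropylsilyloxy)phenyl]oxolane-3-carboxylic acid F3. F3 is decarboxylated thermally in toluene at 110 °C to 10 without halide, water or strong base.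

Further compounds
F1 | step 5 | racemic 4-[1-(4-methoxyphenyl)ethenyl]-1,3-dioxolan-2-one | COc1ccc(C(=C)C2COC(=O)O2)cc1
F2 | step 9 | methyl (2R,3R,4R)-4-[(R)-hydroxy(4-methoxyphenyl)methyl]-2-[4-(triisopropylsilyloxy)phenyl]oxolane-3-carboxylate | COc1ccc([C@H](O)[C@H]2CO[C@@H](c3ccc(O[Si](C(C)C)(C(C)C)C(C)C)cc3)[C@@H]2C(=O)OC)cc1
F3 | step 6 | (2S,4R)-3-(methoxycarbonyl)-4-[1-(4-methoxyphenyl)ethenyl]-2-[4-(triisopropylsilyloxy)phenyl]oxolane-3-carboxylic acid (C3 epimers) | COc1ccc(C(=C)[C@H]2CO[C@@H](c3ccc(O[Si](C(C)C)(C(C)C)C(C)C)cc3)C2(C(=O)O)C(=O)OC)cc1
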